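| flask | starting complex | incoming ligand | protic impurity | remark | time |
|---|---|---|---|---|---|
| teal | 0.20 M | 0.45 equiv | 0.040 M | run made earlier |  |
| green | 0.20 M | 1.8 equiv | 0.040 M | run made earlier |  |
| Monday's | 0.20 M | 2.50 equiv | 0.0400 M |  | 6.0 min |
| Saturday's | 0.20 M | 1.20 equiv | 0.0400 M |  | 6.0 min |
| Thursday's | 0.20 M | 0.500 equiv | 0.0400 M |  | 6.0 min |

| run | time / min | complex with one exchanged / % | starting complex / % |
|---|---|---|---|
| teal | 0.833 | 24.9 | 60.6 |
| teal | 1.50 | 29.5 | 52.0 |
| teal | 2.50 | 32.9 | 47.5 |
| teal | 3.00 | 30.9 | 49.3 |
| green | 0.833 | 52.2 | 28.5 |
| green | 1.50 | 54.3 | 20.8 |
| green | 2.50 | 61.3 | 14.0 |
| green | 3.00 | 59.2 | 13.1 |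

(scatter of a reading: 1 percentage point)

- which of these holds the largest part of the starting complex at the end of Monday's (complex with one exchanged / complex with two exchanged / starting complex)
- which of these holds the largest part of the starting complex at the end of Saturday's (complex with one exchanged / complex with two exchanged / starting complex)
- which of these holds the largest part of the starting complex at the end of Thursday's (complex with one exchanged / complex with two exchanged / starting complex)
- amount of complex with one exchanged at the end of Saturday's, in percent of the starting complex charged

- complex with one exchanged is meant together with its crystals
- solid, in amounts per volume of the solution: crystals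
- reactions considered so far: starting complex + incoming ligand -> leaving ligand + complex with one exchanged; complex with one exchanged + incoming ligand -> leaving ligand + complex with two exchanged; protic impurity + starting complex -> quenched substrate; 2 incoming ligand -> homo dimer; crystals <-> complex with one exchanged

At early times the teal run already shows a loss besides exchange: at 0.833 min starting complex stands at 60.6% and complex with one exchanged at 24.9%. By 3.00 min the two sum to 80.2%. The protic impurity, charged at 0.0400 M against 0.20 M, can take 20.0%, so I call 80.0% the usable complex.

My first estimate is that every ligand lands, which would empty the starting complex on Saturday's, since 1.20 equiv exceeds the usable complex. But teal charged 0.45 equiv and shows 30.9% in complex with one exchanged, so the homo dimer takes a real share.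

So I try a selectivity factor of one: ligand goes to complex in the share [starting complex]/([starting complex]+[incoming ligand]). Integrated, the ratio [incoming ligand]/[starting complex] drops by one for each e-fold fall of [starting complex]. The stranded complex, what remains when the ligand is gone, is then the usable complex times exp(−equivalents/usable complex), which for Saturday's gives 17.9%.

My doubt is whether this fits. It gives 45.6% for teal against a last reading of 49.3%, and 8.43% for green against 13.1%, but those readings stand at 3.00 min, while the formula speaks of the end of the reaction. The green run's starting complex had fallen from 20.8% at 1.50 min to that last reading, so I don't take these gaps as proof that the formula sits low. A second doubt is complex with two exchanged. Green falls 7.7 percentage points short of the usable complex, and I scale that gap with equivalents, which is a guess. Saturday's then holds 57.0% in complex with one exchanged. Monday's strands 3.51%, less than its 65.8% of complex with one exchanged. Thursday's strands 42.8%, more than its 35.0%.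

The forecast names complex with one exchanged for Monday's, complex with one exchanged for Saturday's and starting complex for Thursday's, with 53% (47% to 59%) on Saturday's, “so extra ligand is largely wasted”. Its centre lies below my 57.0%.

Saturday's gives 55.9% of complex with one exchanged and 16.5% of starting complex, against my stranded 17.9%, with 0.663% of the ligand left; the three choices stand as forecast.

    starting complex + incoming ligand → leaving ligand + complex with one exchanged (k = 0.180 L mol⁻¹ s⁻¹)
    complex with one exchanged + incoming ligand → leaving ligand + complex with two exchanged (k = 0.370 L mol⁻¹ s⁻¹)
    protic impurity + starting complex → quenched substrate (k = 0.110 L mol⁻¹ s⁻¹)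
    2 incoming ligand → homo dimer (k = 0.0750 L mol⁻¹ s⁻¹)
    crystals ⇌ complex with one exchanged, rate k5*(cs5 - [complex with one exchanged]) while solid is left; crystals form when [complex with one exchanged] > cs5 (solubility = 2.40 mM, k = 0.270 s⁻¹)

The flask like Saturday's but with 0.480 equiv reckons to 43.9% stranded, and it holds 43.7% of starting complex, with 33.7% of complex with one exchanged and 2.94% of complex with two exchanged.

Readings and results come from a simulation on assumed constants.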